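**Plan**

- Retrosynthesis cuts, in this order: the two ring A aryl–CH2 bonds (C4–CH2Ar and C6–CH2Ar), the bibenzyl CH2–CH2 bond (as a Wittig C=C), and the ring B aryl–CH2 bond to ring C (Suzuki–Miyaura).
- Forward: ring A is prepared as a phenolic benzylphosphonium salt carrying bromine at C2 (steps 1–3); rings B and C are joined by sp3–sp2 coupling and masked as a bis-tosylate aldehyde (steps 4–6); Wittig olefination and diimide reduction give the bibenzyl (steps 7–8). All five benzene rings are bought; no ring is built.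
- Enabling feature: in ring A (C1 OMe, C2 H, C3 OH, C4 and C6 4-hydroxybenzyl, C5 CH2CH2Ar), C4 is ortho to the C3 hydroxyl and para to the C1 methoxy, and C6 is para to the hydroxyl and ortho to the methoxy. Both are nucleophilic carbons of a resorcinol monoether.
- Both carbons are benzylated in one flask by acid-generated p-quinone methide, with bromine occupying C2 and rings B and C deactivated as tosylates. Hydrogenolysis of C–Br and sulfonate cleavage finish the synthesis.
- Stereochemistry: the target has no stereocentre; the Wittig alkene is carried as an E/Z mixture and removed by reduction.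

Key step: step 9

Assumption: compounds 1, 5, 7 and 14 are taken as purchasable; ring A is numbered C1 (OMe) to C6 as above, ring B is the 1,3,5-trisubstituted ring and ring C is the 4-oxygenated benzyl ring attached to it.

**Route**

Step 1
Reactants: 1 methyl 4-bromo-3,5-dihydroxybenzoate
Product: 2 methyl 4-bromo-3-hydroxy-5-methoxybenzoate
Conditions: MeI (1.0 equiv), K2CO3 (1.0 equiv), DMF, 0 °C to rt; chromatography, recovered 1 recycled
Reagents that add atoms: iodomethane, CI
Why: Williamson O-methylation of one of two equivalent phenols; the mono-ether should form statistically and be separable from unreacted 1 and the diether, the ester and aryl bromide being inert to MeI/K2CO3.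

Step 2
Reactants: 2 methyl 4-bromo-3-hydroxy-5-methoxybenzoate
Product: 3 4-bromo-3-hydroxy-5-methoxybenzyl alcohol
Conditions: i-Bu2AlH (3.5 equiv), CH2Cl2/THF, −78 °C to 0 °C; aq. potassium sodium tartrate
Reagents that add atoms: none
Why: hydride reduction of an aryl ester to the benzylic alcohol, the first equivalent of i-Bu2AlH being spent on the phenol; the aryl C–Br bond and the methyl ether should not be touched at low temperature.

Step 3
Reactants: 3 4-bromo-3-hydroxy-5-methoxybenzyl alcohol
Product: 4 (4-bromo-3-hydroxy-5-methoxybenzyl)triphenylphosphonium bromide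
Conditions: Ph3P·HBr (1.1 equiv), MeCN, reflux
Reagents that add atoms: triphenylphosphine hydrobromide, [Br-].[PH+](c1ccccc1)(c1ccccc1)c1ccccc1
Why: direct phosphonium salt formation from a benzylic alcohol (benzylic bromide formed in situ, then SN2 quaternisation of Ph3P); the phenol needs no protection under these acidic conditions.

Step 4
Reactants: 5 4-(chloromethyl)phenyl acetate
Product: 6 4-[(4,4,5,5-tetramethyl-1,3,2-dioxaborolan-2-yl)methyl]phenyl acetate
Conditions: B2pin2 (1.1 equiv), Pd(dba)2 (3 mol %), P(4-MeOC6H4)3 (6 mol %), KOAc (1.5 equiv), toluene, 50 °C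
Reagents that add atoms: bis(pinacolato)diboron, CC1(C)OB(OC1(C)C)B1OC(C)(C)C(C)(C)O1
Why: Miyaura borylation of a benzylic chloride under palladium catalysis with the weak base KOAc, conditions that should leave the aryl acetate intact.

Step 5
Reactants: 6 4-[(4,4,5,5-tetramethyl-1,3,2-dioxaborolan-2-yl)methyl]phenyl acetate and 7 3-bromo-5-hydroxybenzaldehyde
Product: 9 3-hydroxy-5-(4-hydroxybenzyl)benzaldehyde, via coupled aryl acetate 8 (not isolated)
Conditions: 6 (1.3 equiv), Pd(dppf)Cl2·CH2Cl2 (5 mol %), K2CO3 (4 equiv), 1,4-dioxane/H2O (4:1), 90 °C; then dilute HCl to pH 4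
Reagents that add atoms: none
Why: Suzuki–Miyaura sp3–sp2 coupling of a benzylboronic ester with an aryl bromide, which tolerates the aldehyde and the free phenol; the hot aqueous carbonate should hydrolyse the aryl acetate of 8 in the same flask and give the bisphenol directly.

Step 6
Reactants: 9 3-hydroxy-5-(4-hydroxybenzyl)benzaldehyde
Product: 10 3-formyl-5-[4-(tosyloxy)benzyl]phenyl 4-methylbenzenesulfonate
Conditions: TsCl (2.5 equiv), Et3N (4 equiv), DMAP (0.1 equiv), CH2Cl2, 0 °C to rt
Reagents that add atoms: 4-methylbenzenesulfonyl chloride, Cc1ccc(cc1)S(Cl)(=O)=O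
Why: sulfonylation of both phenols; the tosylates should withstand the strong base of step 7 and later deactivate rings B and C towards electrophiles.

Step 7
Reactants: 4 (4-bromo-3-hydroxy-5-methoxybenzyl)triphenylphosphonium bromide and 10 3-formyl-5-[4-(tosyloxy)benzyl]phenyl 4-methylbenzenesulfonate
Product: 12 3-[2-(4-bromo-3-hydroxy-5-methoxyphenyl)ethenyl]-5-[4-(tosyloxy)benzyl]phenyl 4-methylbenzenesulfonate (E/Z mixture), via phenoxide ylide 11 (not isolated)
Conditions: 4 (1.2 equiv), LiN(SiMe3)2 (2.3 equiv), THF, −78 °C to 0 °C; then 10, −78 °C to rt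
Reagents that add atoms: none
Why: Wittig olefination; two equivalents of the non-nucleophilic amide base give ylide 11, whose ylide carbon is not conjugated with the meta phenoxide and should add to the aldehyde of 10, while LiN(SiMe3)2 avoids the bromine–lithium exchange an alkyllithium would risk and the E/Z ratio is irrelevant.

Step 8
Reactants: 12 3-[2-(4-bromo-3-hydroxy-5-methoxyphenyl)ethenyl]-5-[4-(tosyloxy)benzyl]phenyl 4-methylbenzenesulfonate
Product: 13 3-[2-(4-bromo-3-hydroxy-5-methoxyphenyl)ethyl]-5-[4-(tosyloxy)benzyl]phenyl 4-methylbenzenesulfonate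
Conditions: TsNHNH2 (8 equiv, in portions), NaOAc (10 equiv), THF/H2O (1:1), reflux
Reagents that add atoms: none
Why: diimide reduction delivers H2 to the C=C bond by concerted syn transfer and, unlike hydrogenation over palladium, should spare the aryl C–Br bond and the sulfonate esters; both alkene isomers converge on one bibenzyl.

Step 9
Reactants: 13 3-[2-(4-bromo-3-hydroxy-5-methoxyphenyl)ethyl]-5-[4-(tosyloxy)benzyl]phenyl 4-methylbenzenesulfonate and 14 4-hydroxybenzyl alcohol
Product: 17 3-{2-[4-bromo-3-hydroxy-2,6-bis(4-hydroxybenzyl)-5-methoxyphenyl]ethyl}-5-[4-(tosyloxy)benzyl]phenyl 4-methylbenzenesulfonate, via p-quinone methide 15 (not isolated), via C4-monobenzyl bibenzyl 16 (not isolated)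
Conditions: TsOH·H2O (20 mol %), (CF3)2CHOH/CH2Cl2 (1:3), rt, argon; 14 (3 equiv) in MeCN added by syringe pump over 6 h
Reagents that add atoms: none
Why: acid ionises 14 to the 4-hydroxybenzyl cation, the O-protonated form of p-quinone methide 15, and ring A of 13 attacks it first at one of C4 or C6 (drawn as C4 in 16) and then at the other, each attack followed by rearomatising proton loss, so both ring A aryl–CH2 bonds form in one flask. The closest known reaction types are the acid-promoted Friedel–Crafts benzylation of phenols and resorcinol ethers with 4-hydroxybenzyl alcohol and the Friedel–Crafts alkylation of halogen-blocked resorcinols. No ring is closed and no stereocentre is created. The step needs site selectivity within ring A and chemoselectivity against the other rings: C4 is ortho to the C3 hydroxyl and para to the C1 methoxy, C6 is para to the hydroxyl and ortho to the methoxy, the only other doubly activated carbon (C2) carries bromine, and rings B and C are switched off by their electron-withdrawing sulfonate esters. The incoming 4-hydroxybenzyl rings and 14 itself are only singly activated phenols with the para position occupied, and slow addition keeps 15 scarce so that its oligomerisation and over-benzylation should lag behind attack by the resorcinol-type ring A. Any O-benzyl ether formed at the ring A phenol should revert under the acidic conditions and funnel to the C-benzylated product.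

Step 10
Reactants: 17 3-{2-[4-bromo-3-hydroxy-2,6-bis(4-hydroxybenzyl)-5-methoxyphenyl]ethyl}-5-[4-(tosyloxy)benzyl]phenyl 4-methylbenzenesulfonate
Product: 18 3-{2-[3-hydroxy-2,6-bis(4-hydroxybenzyl)-5-methoxyphenyl]ethyl}-5-[4-(tosyloxy)benzyl]phenyl 4-methylbenzenesulfonate
Conditions: H2 (1 atm), 10% Pd/C, Et3N (3 equiv), EtOAc/MeOH, rt
Reagents that add atoms: none
Why: hydrodehalogenation of the aryl C–Br bond over Pd/C with an amine to take up HBr; aryl tosylates, diarylmethane CH2 groups and phenols should be inert under these mild conditions.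

Step 11
Reactants: 18 3-{2-[3-hydroxy-2,6-bis(4-hydroxybenzyl)-5-methoxyphenyl]ethyl}-5-[4-(tosyloxy)benzyl]phenyl 4-methylbenzenesulfonate
Product: 19 3-{2-[3-hydroxy-2,6-bis(4-hydroxybenzyl)-5-methoxyphenyl]ethyl}-5-(4-hydroxybenzyl)phenol (CNP0204120.0)
Conditions: KOH (10 equiv), 1,4-dioxane/H2O (1:1), 90 °C, argon; then 1 M HCl
Reagents that add atoms: none
Why: alkaline hydrolysis of the two aryl sulfonates by hydroxide attack at sulfur; aqueous dioxane instead of an alcohol avoids an alkyl tosylate that could alkylate the phenoxides, and the target has no base-sensitive group or stereocentre.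

**Compound list**

1 | methyl 4-bromo-3,5-dihydroxybenzoate | COC(=O)c1cc(O)c(Br)c(O)c1 | starting material
2 | methyl 4-bromo-3-hydroxy-5-methoxybenzoate | COC(=O)c1cc(O)c(Br)c(OC)c1 | intermediate
3 | 4-bromo-3-hydroxy-5-methoxybenzyl alcohol | OCc1cc(O)c(Br)c(OC)c1 | intermediate
4 | (4-bromo-3-hydroxy-5-methoxybenzyl)triphenylphosphonium bromide | COc1cc(C[P+](c2ccccc2)(c2ccccc2)c2ccccc2)cc(O)c1Br.[Br-] | intermediate
5 | 4-(chloromethyl)phenyl acetate | CC(=O)Oc1ccc(CCl)cc1 | starting material
6 | 4-[(4,4,5,5-tetramethyl-1,3,2-dioxaborolan-2-yl)methyl]phenyl acetate | CC(=O)Oc1ccc(CB2OC(C)(C)C(C)(C)O2)cc1 | intermediate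
7 | 3-bromo-5-hydroxybenzaldehyde | O=Cc1cc(O)cc(Br)c1 | starting material
8 | 4-(3-formyl-5-hydroxybenzyl)phenyl acetate | CC(=O)Oc1ccc(Cc2cc(O)cc(C=O)c2)cc1 | intermediate (not isolated)
9 | 3-hydroxy-5-(4-hydroxybenzyl)benzaldehyde | O=Cc1cc(O)cc(Cc2ccc(O)cc2)c1 | intermediate
10 | 3-formyl-5-[4-(tosyloxy)benzyl]phenyl 4-methylbenzenesulfonate | Cc1ccc(cc1)S(=O)(=O)Oc1ccc(Cc2cc(C=O)cc(OS(=O)(=O)c3ccc(C)cc3)c2)cc1 | intermediate
11 | lithium 2-bromo-3-methoxy-5-[(triphenylphosphoranylidene)methyl]phenolate (phenoxide ylide) | COc1cc(C=P(c2ccccc2)(c2ccccc2)c2ccccc2)cc([O-])c1Br.[Li+] | intermediate (not isolated)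
12 | 3-[2-(4-bromo-3-hydroxy-5-methoxyphenyl)ethenyl]-5-[4-(tosyloxy)benzyl]phenyl 4-methylbenzenesulfonate, E/Z mixture (geometry not defined) | COc1cc(C=Cc2cc(OS(=O)(=O)c3ccc(C)cc3)cc(Cc3ccc(OS(=O)(=O)c4ccc(C)cc4)cc3)c2)cc(O)c1Br | intermediate
13 | 3-[2-(4-bromo-3-hydroxy-5-methoxyphenyl)ethyl]-5-[4-(tosyloxy)benzyl]phenyl 4-methylbenzenesulfonate | COc1cc(CCc2cc(OS(=O)(=O)c3ccc(C)cc3)cc(Cc3ccc(OS(=O)(=O)c4ccc(C)cc4)cc3)c2)cc(O)c1Br | intermediate
14 | 4-hydroxybenzyl alcohol | OCc1ccc(O)cc1 | starting material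
15 | 4-methylidenecyclohexa-2,5-dien-1-one (p-quinone methide) | C=C1C=CC(=O)C=C1 | intermediate (not isolated)
16 | 3-{2-[4-bromo-3-hydroxy-2-(4-hydroxybenzyl)-5-methoxyphenyl]ethyl}-5-[4-(tosyloxy)benzyl]phenyl 4-methylbenzenesulfonate | COc1cc(CCc2cc(OS(=O)(=O)c3ccc(C)cc3)cc(Cc3ccc(OS(=O)(=O)c4ccc(C)cc4)cc3)c2)c(Cc2ccc(O)cc2)c(O)c1Br | intermediate (not isolated)
17 | 3-{2-[4-bromo-3-hydroxy-2,6-bis(4-hydroxybenzyl)-5-methoxyphenyl]ethyl}-5-[4-(tosyloxy)benzyl]phenyl 4-methylbenzenesulfonate | COc1c(Br)c(O)c(Cc2ccc(O)cc2)c(CCc2cc(OS(=O)(=O)c3ccc(C)cc3)cc(Cc3ccc(OS(=O)(=O)c4ccc(C)cc4)cc3)c2)c1Cc1ccc(O)cc1 | intermediate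
18 | 3-{2-[3-hydroxy-2,6-bis(4-hydroxybenzyl)-5-methoxyphenyl]ethyl}-5-[4-(tosyloxy)benzyl]phenyl 4-methylbenzenesulfonate | COc1cc(O)c(Cc2ccc(O)cc2)c(CCc2cc(OS(=O)(=O)c3ccc(C)cc3)cc(Cc3ccc(OS(=O)(=O)c4ccc(C)cc4)cc3)c2)c1Cc1ccc(O)cc1 | intermediate
19 | 3-{2-[3-hydroxy-2,6-bis(4-hydroxybenzyl)-5-methoxyphenyl]ethyl}-5-(4-hydroxybenzyl)phenol (CNP0204120.0) | COc1cc(O)c(Cc2ccc(O)cc2)c(CCc2cc(O)cc(Cc3ccc(O)cc3)c2)c1Cc1ccc(O)cc1 | target

**Count and risks**

Total steps: 11. Longest linear sequence: 8 steps (steps 1–3 then 7–11; the branch through steps 4–6 then 7–11 is equally long).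

Steps most likely to fail:

1. Step 9. The quinone methide may be consumed by self-condensation, the phenol rings already installed may be benzylated further, and the second benzylation at the crowded last free carbon of ring A may stall. The fallback sets out from 13 and replaces the free-phenol electrophile by an O-protected one. 4-(Benzyloxy)benzyl alcohol (OCc1ccc(OCc2ccccc2)cc1, 2.5 equiv) with catalytic TsOH·H2O in (CF3)2CHOH/CH2Cl2 should give 3-{2-[2,6-bis(4-benzyloxybenzyl)-4-bromo-3-hydroxy-5-methoxyphenyl]ethyl}-5-[4-(tosyloxy)benzyl]phenyl 4-methylbenzenesulfonate F1. Hydrogenolysis (H2, 10% Pd/C, NaOAc, EtOAc/MeOH) should then remove both O-benzyl groups and the bromine together, and the route is rejoined at 18.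

2. Step 5. Transmetalation of the benzylboronate may be slow, so that protodeboronation or homocoupling overtakes the cross-coupling. The fallback sets out from 7 and inverts the polarity of the partners. Acetylation (Ac2O, pyridine) should give 3-bromo-5-formylphenyl acetate F2. Miyaura borylation (B2pin2, Pd(dppf)Cl2, KOAc, 1,4-dioxane, 85 °C) should give 3-formyl-5-(4,4,5,5-tetramethyl-1,3,2-dioxaborolan-2-yl)phenyl acetate F3. Coupling of this arylboronate with benzylic chloride 5 (Pd(PPh3)4, anhydrous K3PO4, toluene, 90 °C, so that no phenoxide is present to be O-benzylated) should give 4-(3-acetoxy-5-formylbenzyl)phenyl acetate F4. Methanolysis (K2CO3, MeOH, rt) returns to the route at 9.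

3. Step 7. Double deprotonation of the phenolic phosphonium salt may give a poorly soluble, sluggish ylide, and residual amide base may attack the aldehyde. The fallback sets out from 4 and masks the phenol so that a mono-anionic ylide is used. Silylation (TBSCl, imidazole, CH2Cl2) should give [4-bromo-3-(tert-butyldimethylsilyloxy)-5-methoxybenzyl]triphenylphosphonium bromide F5. Wittig reaction with 10 (LiN(SiMe3)2, 1.0 equiv, THF, −78 °C to rt) should give 3-{2-[4-bromo-3-(tert-butyldimethylsilyloxy)-5-methoxyphenyl]ethenyl}-5-[4-(tosyloxy)benzyl]phenyl 4-methylbenzenesulfonate F6. Desilylation (Bu4NF, AcOH, THF, 0 °C) returns to the route at 12.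

**Further compounds**

F1 | step 9 | 3-{2-[2,6-bis(4-benzyloxybenzyl)-4-bromo-3-hydroxy-5-methoxyphenyl]ethyl}-5-[4-(tosyloxy)benzyl]phenyl 4-methylbenzenesulfonate | COc1c(Br)c(O)c(Cc2ccc(OCc3ccccc3)cc2)c(CCc2cc(OS(=O)(=O)c3ccc(C)cc3)cc(Cc3ccc(OS(=O)(=O)c4ccc(C)cc4)cc3)c2)c1Cc1ccc(OCc2ccccc2)cc1
F2 | step 5 | 3-bromo-5-formylphenyl acetate | CC(=O)Oc1cc(Br)cc(C=O)c1
F3 | step 5 | 3-formyl-5-(4,4,5,5-tetramethyl-1,3,2-dioxaborolan-2-yl)phenyl acetate | CC(=O)Oc1cc(C=O)cc(c1)B1OC(C)(C)C(C)(C)O1
F4 | step 5 | 4-(3-acetoxy-5-formylbenzyl)phenyl acetate | CC(=O)Oc1ccc(Cc2cc(OC(C)=O)cc(C=O)c2)cc1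
F5 | step 7 | [4-bromo-3-(tert-butyldimethylsilyloxy)-5-methoxybenzyl]triphenylphosphonium bromide | COc1cc(C[P+](c2ccccc2)(c2ccccc2)c2ccccc2)cc(O[Si](C)(C)C(C)(C)C)c1Br.[Br-]
F6 | step 7 | 3-{2-[4-bromo-3-(tert-butyldimethylsilyloxy)-5-methoxyphenyl]ethenyl}-5-[4-(tosyloxy)benzyl]phenyl 4-methylbenzenesulfonate (E/Z mixture) | COc1cc(C=Cc2cc(OS(=O)(=O)c3ccc(C)cc3)cc(Cc3ccc(OS(=O)(=O)c4ccc(C)cc4)cc3)c2)cc(O[Si](C)(C)C(C)(C)C)c1Br
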